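**Plan**
Atom labels: lactone ring C1(syringyl)-O2-C3(=O)-C4-C5; ether ring C4-C5-C6H2-O7-C8(catechol). H-C1, H-C4, H-C5 and H-C8 are all cis, so both aryl groups lie on the concave face (C1 S, C4 R, C5 S, C8 S).
Cuts, in order: the two catechol O-Si bonds; C1-O2 (key step); H-C8/H-C4 (syn hydrogenation of a C8=C4 dihydrofuran); O7-C8 (acyl-lactone rearrangement); C4-C8 (aldol, then oxidation); H-C5 (asymmetric hydrogenation); C1=C5 (Stobbe condensation).
Enabling feature: C1 is a benzylic CH2 para to the only free phenol OH (syringyl ring) and gamma to carboxyl C3. C3 stands cis to the C1 side chain on the ether ring, so a p-quinone methide at C1 can be closed to the five-membered lactone.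
Forward: syringaldehyde and dimethyl succinate give the C1-C5(-C6)-C4-C3 chain. A temporary butyrolactone (C3-C4-C5-C6-O) carries it to the aldol, its ring oxygen then becomes O7 of the ether ring, and the lactone ring closes last.
Stereochemistry: C5 comes from Rh-catalysed asymmetric hydrogenation. C4 and C8 come from syn addition of H2 anti to the C5 arylmethyl group, which gives the contra-thermodynamic all-cis acid. C1 comes from the enzyme pocket.

Key step: step 10

Assumption: the Et-DuPhos antipode of step 3 is the one that gives the 3S half-ester (both antipodes are sold; the sense is to be checked on the derived lactone), and the oxidase of step 10 is a variant still to be evolved.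

**Step 1**
Reactants: 1 syringaldehyde
Product: 2 4-(benzyloxy)-3,5-dimethoxybenzaldehyde
Conditions: BnBr, K2CO3, DMF, rt
Reagents that add atoms: benzyl bromide, BrCc1ccccc1
Why: Williamson ether synthesis; the benzyl ether shields the syringyl phenol in the basic steps and leaves in step 9 together with the benzyl ester.

**Step 2**
Reactants: 2 4-(benzyloxy)-3,5-dimethoxybenzaldehyde; 3 dimethyl succinate
Product: 4 (E)-4-[4-(benzyloxy)-3,5-dimethoxyphenyl]-3-(methoxycarbonyl)but-3-enoic acid
Conditions: NaOMe, MeOH, reflux; then aq. HCl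
Reagents that add atoms: none
Why: Stobbe condensation, which is E-selective for aromatic aldehydes and delivers the whole C1-C5(-C6)-C4-C3 chain in one operation, with C3 and C6 differentiated as free acid and methyl ester.

**Step 3**
Reactants: 4 (E)-half-ester
Product: 5 (3S)-4-[4-(benzyloxy)-3,5-dimethoxyphenyl]-3-(methoxycarbonyl)butanoic acid
Conditions: [Rh(cod)(Et-DuPhos)]BF4 (0.5 mol %), H2 (5 atm), MeOH, rt
Reagents that add atoms: none
Why: Rh-catalysed asymmetric hydrogenation of an itaconate-type half-ester, in which chelation of the alkene and the neighbouring carboxyl group to the C2-symmetric Rh-bisphospholane fixes the face of H2 delivery and sets C5 as S, while the benzyl ether is inert to this homogeneous catalyst.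

**Step 4**
Reactants: 5 (3S)-half-ester
Product: 7 (4S)-4-[4-(benzyloxy)-3,5-dimethoxybenzyl]dihydrofuran-2(3H)-one, via hydroxy acid 6 (not isolated)
Conditions: KOH (1 equiv), EtOH; CaCl2, NaBH4, -10 °C to rt; then 2 M HCl, rt
Reagents that add atoms: none
Why: Chemoselective borohydride reduction, in which the carboxylate salt is inert while the methyl ester C6 is reduced to the alcohol 6, which lactonises on acidification; C5 is not touched.

**Step 5**
Reactants: 8 3,4-dihydroxybenzaldehyde
Product: 9 3,4-bis(triisopropylsilyloxy)benzaldehyde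
Conditions: TIPSCl, imidazole, DMF, rt
Reagents that add atoms: chlorotriisopropylsilane, CC(C)[Si](Cl)(C(C)C)C(C)C
Why: Silyl ether formation; the two triisopropylsilyl groups tolerate the enolate, oxidation, acid and hydrogenation steps, deny the catechol ring a free para OH in step 10 and leave at the end under buffered fluoride.

**Step 6**
Reactants: 7 (4S)-lactone; 9 3,4-bis(triisopropylsilyloxy)benzaldehyde
Product: 10 (3R,4S)-4-[4-(benzyloxy)-3,5-dimethoxybenzyl]-3-{[3,4-bis(triisopropylsilyloxy)phenyl](hydroxy)methyl}dihydrofuran-2(3H)-one (both carbinol epimers)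
Conditions: LiHMDS, THF, -78 °C; then 9; AcOH quench
Reagents that add atoms: none
Why: Lithium enolate aldol addition, in which the aldehyde approaches the lactone enolate anti to the C5 arylmethyl group so that C4 forms trans to it; the carbinol centre C8 needs no control because step 7 removes it.

**Step 7**
Reactants: 10 aldol adduct
Product: 11 (3R,4S)-4-[4-(benzyloxy)-3,5-dimethoxybenzyl]-3-[3,4-bis(triisopropylsilyloxy)benzoyl]dihydrofuran-2(3H)-one (3,4-trans)
Conditions: Dess-Martin periodinane, CH2Cl2, 0 °C to rt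
Reagents that add atoms: none
Why: Dess-Martin oxidation of a secondary benzylic alcohol under near-neutral conditions that leave silyl and benzyl ethers alone; C4 becomes an epimerisable beta-dicarbonyl centre that step 8 flattens anyway.

**Step 8**
Reactants: 11 alpha-aroyl lactone
Product: 13 benzyl (4S)-4-[4-(benzyloxy)-3,5-dimethoxybenzyl]-2-[3,4-bis(triisopropylsilyloxy)phenyl]-4,5-dihydrofuran-3-carboxylate, via hydroxy keto ester 12 (not isolated)
Conditions: BnOH (5 equiv), CSA (10 mol %), toluene, 4 Å MS, 80 °C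
Reagents that add atoms: benzyl alcohol, OCc1ccccc1
Why: Acyl-lactone rearrangement, in which acid-catalysed alcoholysis opens the beta-keto lactone to 12, whose C6 hydroxyl adds to the aryl ketone C8 and loses water to give the conjugated enol ether ester; removal of water makes the sequence irreversible, and C5 is not touched.

**Step 9**
Reactants: 13 dihydrofuran benzyl ester
Product: 15 (2S,3R,4S)-2-[3,4-bis(triisopropylsilyloxy)phenyl]-4-(4-hydroxy-3,5-dimethoxybenzyl)tetrahydrofuran-3-carboxylic acid (all-cis), via dihydrofuran acid 14 (not isolated)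
Conditions: H2 (4 atm), 10 % Pd/C, EtOAc, rt
Reagents that add atoms: none
Why: Heterogeneous catalytic hydrogenation, in which hydrogenolysis first frees the acid and the syringyl phenol (14) and syn addition of H2 to C8=C4 from the face opposite the C5 arylmethyl group then sets C4 (R) and C8 (S) together, placing all three substituents cis as is usual when aryl-substituted furans and dihydrofurans are saturated over Pd.

**Step 10**
Reactants: 15 all-cis acid
Product: 17 (3S,3aS,6S,6aR)-6-[3,4-bis(triisopropylsilyloxy)phenyl]-3-(4-hydroxy-3,5-dimethoxyphenyl)tetrahydro-1H,3H-furo[3,4-c]furan-1-one, via p-quinone methide 16 (not isolated)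
Conditions: evolved FAD-dependent 4-alkylphenol oxidase (eugenol oxidase/vanillyl alcohol oxidase type), air, catalase, 15 dosed as its K salt, KPi buffer pH 7.0, 10 % v/v DMSO, MTBE overlay, 25 °C
Reagents that add atoms: none
Why: Proposed new method: the enzyme binds the syringyl phenolate of 15 over the flavin and takes a hydride from C1H2 to flavin N5, which forms the planar p-quinone methide 16, while O2 reoxidises the reduced flavin and catalase removes the H2O2. The closest known reaction type is the benzylic oxidation of 4-alkylphenols by vanillyl alcohol oxidase and eugenol oxidase, in which the same bound quinone methide is captured enantioselectively by water; capture by an internal carboxylate and a substrate of this size are new. The C3 carboxylate, held cis to the C5 side chain on the tetrahydrofuran, adds to C1 by 5-exo-trig 1,6-addition, which closes the lactone ring C1-O2-C3-C4-C5 and restores the aromatic ring. The new stereocentre C1 (S, aryl concave) is controlled by the protein alone: the flavin covers the face that lost the hydride, and the evolved pocket has to hold the C5-C1 rotamer with H-C5 anti to the quinone methide ring, because the free intermediate would relax to the A(1,3)-minimised rotamer and give the convex epimer. Site selectivity is secured in the substrate, since only the syringyl ring carries a free para OH and the silylated catechol ring cannot form a quinone methide at C8-H; preference over water rests on the intramolecular cis carboxylate and on replacing the water-activating aspartate of the parent enzymes by a small neutral residue. The neutral lactone 17 should move into the MTBE layer, away from further oxidation and from phenolate-triggered reopening of C1-O2.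

**Step 11**
Reactants: 17 bis-silyl lactone
Product: 18 (3S,3aS,6S,6aR)-6-(3,4-dihydroxyphenyl)-3-(4-hydroxy-3,5-dimethoxyphenyl)tetrahydro-1H,3H-furo[3,4-c]furan-1-one (target)
Conditions: TBAF (2.2 equiv), AcOH (3 equiv), THF, 0 °C; neutral work-up
Reagents that add atoms: none
Why: Fluoride cleavage of aryl silyl ethers, in which acetic acid keeps all phenols protonated so that no phenolate can expel the C1 carboxylate or O7; none of the four stereocentres is touched.

**Compound list**
1 | syringaldehyde | COc1cc(C=O)cc(OC)c1O | starting material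
2 | 4-(benzyloxy)-3,5-dimethoxybenzaldehyde | COc1cc(C=O)cc(OC)c1OCc1ccccc1 | intermediate
3 | dimethyl succinate | COC(=O)CCC(=O)OC | starting material
4 | (E)-4-[4-(benzyloxy)-3,5-dimethoxyphenyl]-3-(methoxycarbonyl)but-3-enoic acid | COC(=O)/C(CC(=O)O)=C/c1cc(OC)c(OCc2ccccc2)c(OC)c1 | intermediate
5 | (3S)-4-[4-(benzyloxy)-3,5-dimethoxyphenyl]-3-(methoxycarbonyl)butanoic acid | COC(=O)[C@H](CC(=O)O)Cc1cc(OC)c(OCc2ccccc2)c(OC)c1 | intermediate
6 | (3S)-3-[4-(benzyloxy)-3,5-dimethoxybenzyl]-4-hydroxybutanoic acid (not isolated) | OC[C@H](CC(=O)O)Cc1cc(OC)c(OCc2ccccc2)c(OC)c1 | intermediate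
7 | (4S)-4-[4-(benzyloxy)-3,5-dimethoxybenzyl]dihydrofuran-2(3H)-one | O=C1C[C@H](Cc2cc(OC)c(OCc3ccccc3)c(OC)c2)CO1 | intermediate
8 | 3,4-dihydroxybenzaldehyde | O=Cc1ccc(O)c(O)c1 | starting material
9 | 3,4-bis(triisopropylsilyloxy)benzaldehyde | O=Cc1ccc(O[Si](C(C)C)(C(C)C)C(C)C)c(O[Si](C(C)C)(C(C)C)C(C)C)c1 | intermediate
10 | (3R,4S)-aldol adduct, both carbinol epimers | O=C1[C@@H](C(O)c2ccc(O[Si](C(C)C)(C(C)C)C(C)C)c(O[Si](C(C)C)(C(C)C)C(C)C)c2)[C@H](Cc2cc(OC)c(OCc3ccccc3)c(OC)c2)CO1 | intermediate
11 | (3R,4S)-alpha-aroyl lactone, 3,4-trans | O=C1[C@@H](C(=O)c2ccc(O[Si](C(C)C)(C(C)C)C(C)C)c(O[Si](C(C)C)(C(C)C)C(C)C)c2)[C@H](Cc2cc(OC)c(OCc3ccccc3)c(OC)c2)CO1 | intermediate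
12 | benzyl (3S)-3-[4-(benzyloxy)-3,5-dimethoxybenzyl]-2-[3,4-bis(triisopropylsilyloxy)benzoyl]-4-hydroxybutanoate, C2 labile (not isolated) | O=C(OCc1ccccc1)C(C(=O)c1ccc(O[Si](C(C)C)(C(C)C)C(C)C)c(O[Si](C(C)C)(C(C)C)C(C)C)c1)[C@H](Cc1cc(OC)c(OCc2ccccc2)c(OC)c1)CO | intermediate
13 | benzyl (4S)-4-[4-(benzyloxy)-3,5-dimethoxybenzyl]-2-[3,4-bis(triisopropylsilyloxy)phenyl]-4,5-dihydrofuran-3-carboxylate | O=C(OCc1ccccc1)C1=C(c2ccc(O[Si](C(C)C)(C(C)C)C(C)C)c(O[Si](C(C)C)(C(C)C)C(C)C)c2)OC[C@H]1Cc1cc(OC)c(OCc2ccccc2)c(OC)c1 | intermediate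
14 | (4S)-2-[3,4-bis(triisopropylsilyloxy)phenyl]-4-(4-hydroxy-3,5-dimethoxybenzyl)-4,5-dihydrofuran-3-carboxylic acid (not isolated) | O=C(O)C1=C(c2ccc(O[Si](C(C)C)(C(C)C)C(C)C)c(O[Si](C(C)C)(C(C)C)C(C)C)c2)OC[C@H]1Cc1cc(OC)c(O)c(OC)c1 | intermediate
15 | (2S,3R,4S)-2-[3,4-bis(triisopropylsilyloxy)phenyl]-4-(4-hydroxy-3,5-dimethoxybenzyl)tetrahydrofuran-3-carboxylic acid, all-cis | COc1cc(C[C@@H]2CO[C@H](c3ccc(O[Si](C(C)C)(C(C)C)C(C)C)c(O[Si](C(C)C)(C(C)C)C(C)C)c3)[C@@H]2C(=O)O)cc(OC)c1O | intermediate
16 | (2S,3R,4S)-2-[3,4-bis(triisopropylsilyloxy)phenyl]-4-[(3,5-dimethoxy-4-oxocyclohexa-2,5-dien-1-ylidene)methyl]tetrahydrofuran-3-carboxylic acid (not isolated) | COC1=CC(=C[C@@H]2CO[C@H](c3ccc(O[Si](C(C)C)(C(C)C)C(C)C)c(O[Si](C(C)C)(C(C)C)C(C)C)c3)[C@@H]2C(=O)O)C=C(OC)C1=O | intermediate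
17 | (3S,3aS,6S,6aR)-6-[3,4-bis(triisopropylsilyloxy)phenyl]-3-(4-hydroxy-3,5-dimethoxyphenyl)tetrahydro-1H,3H-furo[3,4-c]furan-1-one | COc1cc([C@H]2OC(=O)[C@@H]3[C@H]2CO[C@@H]3c2ccc(O[Si](C(C)C)(C(C)C)C(C)C)c(O[Si](C(C)C)(C(C)C)C(C)C)c2)cc(OC)c1O | intermediate
18 | (3S,3aS,6S,6aR)-6-(3,4-dihydroxyphenyl)-3-(4-hydroxy-3,5-dimethoxyphenyl)tetrahydro-1H,3H-furo[3,4-c]furan-1-one | COc1cc([C@H]2OC(=O)[C@@H]3[C@H]2CO[C@@H]3c2ccc(O)c(O)c2)cc(OC)c1O | target

Total steps: 11. Longest linear sequence: 10 (steps 1-4 and 6-11).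

**Steps most likely to fail**

**Step 10.**
- What may go wrong: the bulky acid may not be admitted to the flavin site. The bound quinone methide may close from the relaxed rotamer, giving poor facial selectivity at C1. Water may outrun the carboxylate. The lactone may reopen through its phenolate and epimerise at C1.
- The fallback uses known chemistry. It sets C1 by hydrogen delivery to a bicyclic alkene instead of by C-O bond formation. It sets out from 15 and returns at 17.
- DDQ (2.2 equiv) in wet dioxane carries the p-hydroxybenzylic CH2 through to the aryl ketone and should give the gamma-keto acid F1.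
- Ac2O/NaOAc closes F1 to the enol lactone acetate F2 (C1=C5 double bond, phenol acetylated), which erases C5.
- Hydrogenation over Rh/Al2O3 (1 atm, EtOAc) adds H2 syn from the convex face. This is the face of H-C4; the other face is covered by the C8 aryl group. H-C1 and H-C5 therefore end up cis to H-C4, which gives the concave-aryl lactone acetate F3.
- Lipase-catalysed butanolysis (Candida antarctica lipase B, n-BuOH, MTBE) removes the acetate under neutral conditions and gives 17.

**Step 9.**
- What may go wrong: saturation of the tetrasubstituted push-pull alkene may be slow. Facial selectivity may erode if the syringyl ring adsorbs on the metal. Prolonged exposure may cause hydrogenolysis of the benzylic C8-O7 bond.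
- The fallback sets each centre separately and closes the ether ring by substitution at the primary carbon C6. It sets out from 11 and returns at 15.
- Asymmetric transfer hydrogenation (Ru(p-cymene)(TsDPEN) antipode giving the S carbinol, HCO2H/Et3N) should give the hydroxy lactone F4. Here C8 is catalyst-controlled and C4 stays trans to the C5 side chain. This trans relation becomes cis once C8 replaces C3 as ring member.
- One equivalent of LiOH (THF-water, 0 °C) followed by BnBr on the dried carboxylate salt gives the diol benzyl ester F5.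
- TsCl/pyridine at 0 °C sulfonylates only the primary hydroxyl, giving the primary tosylate F6.
- Warming with iPr2NEt in MeCN lets the C8 hydroxyl displace the tosylate (5-exo-tet, no stereocentre involved) to give the all-cis tetrahydrofuran benzyl ester F7.
- Brief hydrogenolysis (H2, 1 atm, Pd/C, EtOAc) gives 15.

**Step 8.**
- What may go wrong: alcoholysis of the lactone may be incomplete. Silyl groups may be lost under acid and heat. The electron-rich rings may be benzylated.
- The fallback installs the ester by carboxylate alkylation, so no acid-catalysed alcoholysis is needed. It sets out from 10 and returns at 12, and from there at 13.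
- LiOH (1 equiv) opens 10, and BnBr alkylates the salt to the diol benzyl ester F8 (carbinol epimers).
- MnO2 oxidises only the benzylic carbinol and gives 12.
- 12 loses water with PPTS and molecular sieves at room temperature to give 13.

**Further compounds**
F1 | step 10 | (2S,3R,4S)-2-[3,4-bis(triisopropylsilyloxy)phenyl]-4-(4-hydroxy-3,5-dimethoxybenzoyl)tetrahydrofuran-3-carboxylic acid | COc1cc(C(=O)[C@@H]2CO[C@H](c3ccc(O[Si](C(C)C)(C(C)C)C(C)C)c(O[Si](C(C)C)(C(C)C)C(C)C)c3)[C@@H]2C(=O)O)cc(OC)c1O
F2 | step 10 | (6S,6aR)-3-(4-acetoxy-3,5-dimethoxyphenyl)-6-[3,4-bis(triisopropylsilyloxy)phenyl]-6,6a-dihydro-1H,4H-furo[3,4-c]furan-1-one | COc1cc(C2=C3CO[C@H](c4ccc(O[Si](C(C)C)(C(C)C)C(C)C)c(O[Si](C(C)C)(C(C)C)C(C)C)c4)[C@@H]3C(=O)O2)cc(OC)c1OC(C)=O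
F3 | step 10 | (3S,3aS,6S,6aR)-3-(4-acetoxy-3,5-dimethoxyphenyl)-6-[3,4-bis(triisopropylsilyloxy)phenyl]tetrahydro-1H,3H-furo[3,4-c]furan-1-one | COc1cc([C@H]2OC(=O)[C@@H]3[C@H]2CO[C@@H]3c2ccc(O[Si](C(C)C)(C(C)C)C(C)C)c(O[Si](C(C)C)(C(C)C)C(C)C)c2)cc(OC)c1OC(C)=O
F4 | step 9 | (3R,4S)-4-[4-(benzyloxy)-3,5-dimethoxybenzyl]-3-{(S)-[3,4-bis(triisopropylsilyloxy)phenyl](hydroxy)methyl}dihydrofuran-2(3H)-one | O=C1[C@@H]([C@H](O)c2ccc(O[Si](C(C)C)(C(C)C)C(C)C)c(O[Si](C(C)C)(C(C)C)C(C)C)c2)[C@H](Cc2cc(OC)c(OCc3ccccc3)c(OC)c2)CO1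
F5 | step 9 | benzyl (2R,3S)-3-[4-(benzyloxy)-3,5-dimethoxybenzyl]-2-{(S)-[3,4-bis(triisopropylsilyloxy)phenyl](hydroxy)methyl}-4-hydroxybutanoate | O=C(OCc1ccccc1)[C@@H]([C@H](O)c1ccc(O[Si](C(C)C)(C(C)C)C(C)C)c(O[Si](C(C)C)(C(C)C)C(C)C)c1)[C@H](Cc1cc(OC)c(OCc2ccccc2)c(OC)c1)CO
F6 | step 9 | benzyl (2R,3S)-3-[4-(benzyloxy)-3,5-dimethoxybenzyl]-2-{(S)-[3,4-bis(triisopropylsilyloxy)phenyl](hydroxy)methyl}-4-(tosyloxy)butanoate | O=C(OCc1ccccc1)[C@@H]([C@H](O)c1ccc(O[Si](C(C)C)(C(C)C)C(C)C)c(O[Si](C(C)C)(C(C)C)C(C)C)c1)[C@H](Cc1cc(OC)c(OCc2ccccc2)c(OC)c1)COS(=O)(=O)c1ccc(C)cc1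
F7 | step 9 | benzyl (2S,3R,4S)-4-[4-(benzyloxy)-3,5-dimethoxybenzyl]-2-[3,4-bis(triisopropylsilyloxy)phenyl]tetrahydrofuran-3-carboxylate | COc1cc(C[C@@H]2CO[C@H](c3ccc(O[Si](C(C)C)(C(C)C)C(C)C)c(O[Si](C(C)C)(C(C)C)C(C)C)c3)[C@@H]2C(=O)OCc2ccccc2)cc(OC)c1OCc1ccccc1
F8 | step 8 | benzyl (2R,3S)-3-[4-(benzyloxy)-3,5-dimethoxybenzyl]-2-{[3,4-bis(triisopropylsilyloxy)phenyl](hydroxy)methyl}-4-hydroxybutanoate, carbinol epimers | O=C(OCc1ccccc1)[C@@H](C(O)c1ccc(O[Si](C(C)C)(C(C)C)C(C)C)c(O[Si](C(C)C)(C(C)C)C(C)C)c1)[C@H](Cc1cc(OC)c(OCc2ccccc2)c(OC)c1)CO
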